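# Target (27): proposed total synthesis

**Retrosynthesis**
1. The target (27) comes from TES removal after acetylation of the side-chain carbinol. That carbinol is made by a Nozaki–Hiyama–Kishi (NHK) coupling of 3-iodo enol ether 18 with the (R)-α-benzoyloxy aldehyde 24 (polar Felkin control).
2. The nine-membered ring is closed by an intramolecular Ni-catalysed ynal reductive cyclisation of 16. This forms the o–b bond, the exocyclic methylene and the o-OSiEt3 carbinol.
3. The cis-fused acetoxy-dihydropyran and its d/c/i stereotriad come from one Cr(III)-catalysed inverse-demand oxa-Diels–Alder reaction (the new step). Enal 9 reacts with (Z)-enol acetate 12.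
4. Enal 9 comes from cross-metathesis of alkene 5 with chiral-pool acetate 3 (E-trisubstituted alkene, n stereocentre), then Wittig homologation.
5. Aldehyde 24 comes from an alkenyl Grignard addition to diethyl oxalate, then Noyori asymmetric transfer hydrogenation (sets h), benzoylation and DIBAL-H reduction.

**Assumptions**
- (S)-But-3-ene-1,2-diol, 4-methylpent-4-en-1-ol, 1,4-bis(trimethylsilyl)butadiyne, 1-bromo-2-methylpropene and diethyl oxalate are commercial.
- Each chiral catalyst enantiomer is the one that gives the depicted configuration.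

## Route

**Step 1**
Reactants: 1 (S)-but-3-ene-1,2-diol
Product: 2 (S)-1-(tert-butyldiphenylsilyloxy)but-3-en-2-ol
Conditions: TBDPSCl, imidazole, CH2Cl2, 0 °C
Reagents that add atoms: TBDPSCl, CC(C)(C)[Si](Cl)(c1ccccc1)c1ccccc1
Why: Silylation is selective for the primary alcohol, and the chiral carbinol is untouched.

**Step 2**
Reactants: 2
Product: 3 (S)-1-(TBDPSO)but-3-en-2-yl acetate
Conditions: Ac2O, Et3N, DMAP, CH2Cl2, 0 °C
Reagents that add atoms: Ac2O, CC(=O)OC(C)=O
Why: Simple acylation gives the cross-metathesis partner, which carries the n stereocentre (S).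

**Step 3**
Reactants: 4 4-methylpent-4-en-1-ol
Product: 5 TBS ether of 4
Conditions: TBSCl, imidazole, CH2Cl2, 0 °C
Reagents that add atoms: TBSCl, CC(C)(C)[Si](C)(C)Cl
Why: This protects the primary alcohol before metathesis.

**Step 4**
Reactants: 5 (1 equiv), 3 (2 equiv)
Product: 6 (S,E)-TBSO(CH2)3C(Me)=CH–CH(OAc)CH2OTBDPS
Conditions: Hoveyda–Grubbs II (5 mol%), CH2Cl2, 40 °C
Reagents that add atoms: none
Why: Cross-metathesis of a 1,1-disubstituted alkene with an allylic acetate gives the E-trisubstituted alkene l=m, and n is retained.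

**Step 5**
Reactants: 6
Product: 7 primary alcohol (TBS removed, TBDPS kept)
Conditions: HF·py, pyridine, THF, 0 °C
Reagents that add atoms: none
Why: A primary TBS ether is cleaved far faster than a primary TBDPS ether, and the acetate is untouched.

**Step 6**
Reactants: 7
Product: 8 aldehyde OHC(CH2)2C(Me)=CH–CH(OAc)CH2OTBDPS
Conditions: DMP, NaHCO3, CH2Cl2, rt
Reagents that add atoms: none
Why: Buffered Dess–Martin oxidation; the aldehyde is γ,δ-unsaturated and has no epimerisable centre.

**Step 7**
Reactants: 8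
Product: 9 (2E,6E,8S)-8-acetoxy-9-(TBDPSO)-6-methylnona-2,6-dienal
Conditions: Ph3P=CHCHO, toluene, 80 °C
Reagents that add atoms: (formylmethylene)triphenylphosphorane, O=CC=P(c1ccccc1)(c1ccccc1)c1ccccc1
Why: Stabilised-ylide Wittig two-carbon homologation gives the E-enal, which is the heterodiene for step 10.

**Step 8**
Reactants: 10 1,4-bis(trimethylsilyl)buta-1,3-diyne
Product: 11 4-(trimethylsilyl)buta-1,3-diyne (used as a solution)
Conditions: MeLi·LiBr, THF, −78→0 °C; then aq. NH4Cl
Reagents that add atoms: none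
Why: Methyl attacks silicon to cleave one C–SiMe3 bond (Me4Si is lost), and the diynyl anion is protonated on quench.

**Step 9**
Reactants: 11
Product: 12 (Z)-4-(trimethylsilyl)but-1-en-3-yn-1-yl acetate
Conditions: AcOH, [RuCl2(p-cymene)]2 (2.5 mol%), P(4-FC6H4)3 (10 mol%), DMAP (10 mol%), toluene, 80 °C
Reagents that add atoms: AcOH, CC(=O)O
Why: Ru-catalysed anti-Markovnikov hydro-acyloxylation of the terminal alkyne gives the Z-enol ester.

**Step 10 (key new step)**
Reactants: 9 enal, 12 (Z)-enol acetate (3 equiv)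
Product: 13 (2R,3S,4R)-2-acetoxy-3-(TMS-ethynyl)-4-[(3E,5S)-5-acetoxy-6-(TBDPSO)-3-methylhex-3-en-1-yl]-3,4-dihydro-2H-pyran (all-cis)
Conditions: tridentate Schiff-base Cr(III)Cl catalyst (10 mol%), 4 Å MS, TBME, 25 °C, 72 h
Reagents that add atoms: none
Why: Proposed new method: a Lewis-acid-catalysed inverse-demand oxa-Diels–Alder of a β-alkyl enal with a (Z)-1-acyloxy-enyne, in which Cr(III) lowers the enal LUMO, the nucleophilic enol-acetate carbon c bonds to the enal β-carbon i, and the oxocarbenium closes onto the carbonyl oxygen; the closest known reaction is the Cr(III)-catalysed enal/enol-ether oxa-Diels–Alder, extended here to an enol acetate dienophile, where the endo TS with a Z-dienophile and an E-enal places the OAc, alkynyl and side-chain groups all cis (d, c and i), the catalyst enantiomer sets the absolute configuration, and the dihydropyran, the acylal and the enol ether C5=C6 form in one step.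

**Step 11**
Reactants: 13
Product: 14 terminal alkyne
Conditions: AgNO3 (20 mol%), acetone/H2O (10:1), rt
Reagents that add atoms: none
Why: Ag(I)-catalysed C(sp)–Si protodesilylation is neutral and leaves the acylal, enol ether and acetates intact.

**Step 12**
Reactants: 14
Product: 15 primary alcohol (o-OH precursor)
Conditions: HF·py, pyridine, THF, 0 °C→rt
Reagents that add atoms: none
Why: Buffered fluoride removes the TBDPS group; acid is kept to a minimum for the acylal.

**Step 13**
Reactants: 15
Product: 16 ynal (α-acetoxy aldehyde; used crude)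
Conditions: DMP, NaHCO3, CH2Cl2, 0 °C
Reagents that add atoms: none
Why: Mild, buffered oxidation of the primary alcohol avoids epimerisation at n and leaves the alkyne and enol ether alone.

**Step 14**
Reactants: 16
Product: 17 nine-membered carbocycle with o-OSiEt3 and exocyclic methylene, cis-fused to the dihydropyran
Conditions: Ni(cod)2 (20 mol%), PBu3 (40 mol%), Et3SiH (3 equiv), THF/toluene, 2 mM, syringe-pump addition over 8 h, 25 °C
Reagents that add atoms: triethylsilane, CC[SiH](CC)CC
Why: Ni(0) oxidative cyclisation of the ynal gives an oxanickelacycle in the exo mode, with the aldehyde carbon bonding to the internal alkyne carbon b. σ-Bond metathesis with the silane delivers H to the terminal carbon a (=CH2) and silylates O, giving the o carbinol (S) under substrate control from the n-OAc centre; the E-alkene is retained, and this is a known reaction type applied to a nine-membered ring.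

**Step 15**
Reactants: 17
Product: 18 3-iodo enol ether (iodine on carbon f)
Conditions: NIS, AgNO3 (cat.), MeCN, 0 °C→rt
Reagents that add atoms: N-iodosuccinimide, O=C1CCC(=O)N1I
Why: As in 2-iodoglycal synthesis, the enol ether β-carbon f is iodinated and then loses H+, and the isolated alkenes are far less nucleophilic.

**Step 16**
Reactants: 19 1-bromo-2-methylprop-1-ene, 20 diethyl oxalate
Product: 21 ethyl 4-methyl-2-oxopent-3-enoate
Conditions: Mg, THF (Grignard from 19); then 20 (2 equiv), −78 °C
Reagents that add atoms: none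
Why: Single addition of the alkenyl Grignard to the oxalate gives the α-keto ester.

**Step 17**
Reactants: 21
Product: 22 ethyl (R)-2-hydroxy-4-methylpent-3-enoate
Conditions: RuCl[TsDPEN](p-cymene) (1 mol%, enantiomer chosen to give R), HCO2H/Et3N, CH2Cl2, rt
Reagents that add atoms: none
Why: Noyori asymmetric transfer hydrogenation of the ketone sets h (R).

**Step 18**
Reactants: 22
Product: 23 ethyl (R)-2-(benzoyloxy)-4-methylpent-3-enoate
Conditions: BzCl, pyridine, DMAP (cat.), CH2Cl2, 0 °C
Reagents that add atoms: BzCl, O=C(Cl)c1ccccc1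
Why: Benzoylation installs the OBz group with no stereochemical change.

**Step 19**
Reactants: 23
Product: 24 (R)-2-(benzoyloxy)-4-methylpent-3-enal (used crude)
Conditions: DIBAL-H (1.05 equiv), toluene, −78 °C
Reagents that add atoms: none
Why: The ethyl ester, activated by the α-OBz group, is reduced to the aldehyde faster than the benzoate, and the tetrahedral aluminium hemiacetal is stable at −78 °C.

**Step 20**
Reactants: 18, 24 (2 equiv)
Product: 25 side-chain carbinol (g-OH), o-OTES still in place
Conditions: CrCl2 (8 equiv), NiCl2 (2 mol%), DMF, rt, 24 h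
Reagents that add atoms: none
Why: Nozaki–Hiyama–Kishi coupling of the vinyl iodide with the α-benzoyloxy aldehyde follows the polar Felkin–Anh model (nucleophile anti to C–OBz), which gives the anti relationship between g-OH (S) and h-OBz (R).

**Step 21**
Reactants: 25
Product: 26 g-OAc compound
Conditions: Ac2O, pyridine, DMAP (cat.), CH2Cl2, 0 °C
Reagents that add atoms: Ac2O, CC(=O)OC(C)=O
Why: Acylation of the carbinol proceeds with retention.

**Step 22**
Reactants: 26
Product: 27 target
Conditions: HF·py, pyridine, THF, 0 °C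
Reagents that add atoms: none
Why: Buffered fluoride cleaves the secondary TES ether to give the free o-OH, while the acetates, benzoate and acylal survive.

## Compound list

1 | (S)-but-3-ene-1,2-diol | C=C[C@H](O)CO | starting material
2 | (S)-1-(TBDPSO)but-3-en-2-ol | C=C[C@H](O)CO[Si](c1ccccc1)(c1ccccc1)C(C)(C)C | intermediate
3 | (S)-1-(TBDPSO)but-3-en-2-yl acetate | C=C[C@H](OC(C)=O)CO[Si](c1ccccc1)(c1ccccc1)C(C)(C)C | intermediate
4 | 4-methylpent-4-en-1-ol | C=C(C)CCCO | starting material
5 | TBS ether of 4 | C=C(C)CCCO[Si](C)(C)C(C)(C)C | intermediate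
6 | (S,E)-TBSO(CH2)3C(Me)=CH–CH(OAc)CH2OTBDPS | CC(C)(C)[Si](C)(C)OCCC/C(C)=C/[C@H](OC(C)=O)CO[Si](c1ccccc1)(c1ccccc1)C(C)(C)C | intermediate
7 | primary alcohol from 6 | OCCC/C(C)=C/[C@H](OC(C)=O)CO[Si](c1ccccc1)(c1ccccc1)C(C)(C)C | intermediate
8 | aldehyde from 7 | O=CCC/C(C)=C/[C@H](OC(C)=O)CO[Si](c1ccccc1)(c1ccccc1)C(C)(C)C | intermediate
9 | (2E,6E,8S)-8-acetoxy-9-(TBDPSO)-6-methylnona-2,6-dienal | O=C/C=C/CC/C(C)=C/[C@H](OC(C)=O)CO[Si](c1ccccc1)(c1ccccc1)C(C)(C)C | intermediate
10 | 1,4-bis(trimethylsilyl)buta-1,3-diyne | C[Si](C)(C)C#CC#C[Si](C)(C)C | starting material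
11 | 4-(trimethylsilyl)buta-1,3-diyne | C[Si](C)(C)C#CC#C | intermediate
12 | (Z)-4-(TMS)but-1-en-3-yn-1-yl acetate | CC(=O)O/C=C\C#C[Si](C)(C)C | intermediate
13 | oxa-Diels–Alder adduct (2R,3S,4R, all-cis) | C[Si](C)(C)C#C[C@H]1[C@@H](OC(C)=O)OC=C[C@H]1CC/C(C)=C/[C@H](OC(C)=O)CO[Si](c2ccccc2)(c2ccccc2)C(C)(C)C | intermediate
14 | terminal alkyne | C#C[C@H]1[C@@H](OC(C)=O)OC=C[C@H]1CC/C(C)=C/[C@H](OC(C)=O)CO[Si](c2ccccc2)(c2ccccc2)C(C)(C)C | intermediate
15 | primary alcohol | C#C[C@H]1[C@@H](OC(C)=O)OC=C[C@H]1CC/C(C)=C/[C@H](OC(C)=O)CO | intermediate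
16 | ynal | C#C[C@H]1[C@@H](OC(C)=O)OC=C[C@H]1CC/C(C)=C/[C@H](OC(C)=O)C=O | intermediate
17 | nine-membered carbocycle, o-OTES | C=C1[C@H]2[C@@H](OC(C)=O)OC=C[C@H]2CC/C(C)=C/[C@H](OC(C)=O)[C@H]1O[Si](CC)(CC)CC | intermediate
18 | 3-iodo enol ether | C=C1[C@H]2[C@@H](OC(C)=O)OC=C(I)[C@H]2CC/C(C)=C/[C@H](OC(C)=O)[C@H]1O[Si](CC)(CC)CC | intermediate
19 | 1-bromo-2-methylprop-1-ene | CC(C)=CBr | starting material
20 | diethyl oxalate | CCOC(=O)C(=O)OCC | starting material
21 | ethyl 4-methyl-2-oxopent-3-enoate | CC(C)=CC(=O)C(=O)OCC | intermediate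
22 | ethyl (R)-2-hydroxy-4-methylpent-3-enoate | CC(C)=C[C@@H](O)C(=O)OCC | intermediate
23 | ethyl (R)-2-(benzoyloxy)-4-methylpent-3-enoate | CC(C)=C[C@@H](OC(=O)c1ccccc1)C(=O)OCC | intermediate
24 | (R)-2-(benzoyloxy)-4-methylpent-3-enal | CC(C)=C[C@@H](OC(=O)c1ccccc1)C=O | intermediate
25 | NHK adduct (g-OH) | C=C1[C@H]2[C@@H](OC(C)=O)OC=C([C@H](O)[C@@H](C=C(C)C)OC(=O)c3ccccc3)[C@H]2CC/C(C)=C/[C@H](OC(C)=O)[C@H]1O[Si](CC)(CC)CC | intermediate
26 | g-OAc, o-OTES | C=C1[C@H]2[C@@H](OC(C)=O)OC=C([C@H](OC(C)=O)[C@@H](C=C(C)C)OC(=O)c3ccccc3)[C@H]2CC/C(C)=C/[C@H](OC(C)=O)[C@H]1O[Si](CC)(CC)CC | intermediate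
27 | target | C=C1[C@H]2[C@@H](OC(C)=O)OC=C([C@H](OC(C)=O)[C@@H](C=C(C)C)OC(=O)c3ccccc3)[C@H]2CC/C(C)=C/[C@H](OC(C)=O)[C@H]1O | target

## Totals

**Total steps:** 22.

**Longest linear sequence:** 15 (steps 1, 2, 4, 5, 6, 7, 10, 11, 12, 13, 14, 15, 20, 21, 22; compounds 1→2→3→6→7→8→9→13→14→15→16→17→18→25→26→27). The parallel branches are shorter: the diyne branch (steps 8, 9) has 2 steps before step 10, the side-chain branch (steps 16–19) has 4 steps before step 20, and the TBS-ether branch (step 3) has 1 step before step 4.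

**Three steps most likely to fail**
1. **Step 10 (the new oxa-Diels–Alder).** An enol acetate that also carries an alkynyl group may be too weakly nucleophilic, and the endo/anomer control is unproven.
   - Fallback: use the (Z)-1-methoxy-enyne (Wittig of 3-TMS-propynal with Ph3P=CHOMe, Z isomer separated) in the established Cr(III) enal/enol-ether oxa-Diels–Alder. Then convert the 2-OMe to 2-OAc by Ac2O/BF3·OEt2 acetolysis and separate the anomers.
2. **Step 14 (Ni-catalysed nine-membered-ring ynal cyclisation).** Risks are oligomerisation, Ni(0) ionisation of the n-allylic acetate, and uncontrolled o configuration.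
   - Fallback: from alcohol 15, run Cp*Ru-catalysed Markovnikov hydrostannylation of the terminal alkyne and Sn→I exchange with NIS in MeCN at −40 °C to give the 1,1-disubstituted vinyl iodide. Then oxidise with DMP to the aldehyde and close the ring by CrCl2/NiCl2 NHK macrocyclisation at about 1 mM.
3. **Step 20 (NHK of the enol-ether vinyl iodide with the labile α-benzoyloxy aldehyde).** Risks are low dr, aldehyde racemisation, and ionisation of the acylal.
   - Fallback: Miyaura borylation of 18 (Pd(dppf)Cl2, B2pin2, KOAc), then Rh(I)-catalysed 1,2-addition of the alkenylboronate to aldehyde 24.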